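## Retrosynthetic overview

1. The target is an all-trans oxolane (O1, C2 to C5) with ring A (4-hydroxy-3,5-dimethoxyphenyl) on C2 and ring B (3,4,5-trimethoxyphenyl) on C5. The feature used is that C3 and C4 each carry one CH2OH carbon, trans to each other and, at C4, to ring B on C5. C3 and C4 are therefore treated as the α- and β-carbons of a 5-aryl butenolide whose carbonyl carbon is C2 and whose only stereocentre is C5.
2. C2–ring A and C2–H: a silyl-protected ring A aryllithium is added to the lactone carbonyl and the hemiketal is reduced with a silane, which sets C2. One fluoride step then frees all three hydroxyls.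
3. C4–CH2 and C3–CH2: a silylmethyl Grignard reagent (masked hydroxymethyl) is added 1,4 to the (R)-butenolide under copper mediation and the enolate is captured by formaldehyde in the same flask, which sets C4 and C3 from C5.
4. Ring order: the only ring construction is the butenolide, by ring-closing metathesis of the acrylate of lipase-resolved (R)-1-(3,4,5-trimethoxyphenyl)prop-2-en-1-ol. This lactone ring is later reduced at C2 to the oxolane, so no second ring closure is needed.

Key step: step 7

Assumption: the lipase is taken to acylate the (R)-enantiomer of the aryl vinyl carbinol, as Kazlauskas' rule predicts with aryl as the large and vinyl as the medium group, so the (R)-ester is the material carried on.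

## Route

Step 1
Reactants: 1 3,4,5-trimethoxybenzaldehyde; 2 vinylmagnesium bromide
Product: 3 rac-1-(3,4,5-trimethoxyphenyl)prop-2-en-1-ol
Conditions: CH2=CHMgBr (1.2 equiv), THF, 0 °C; aqueous work-up
Reagents that add atoms: none
Why: Grignard 1,2-addition of the vinyl nucleophile to the aldehyde should give the allylic carbinol, whose new centre is formed racemic and is resolved in step 2.

Step 2
Reactants: 3 rac-1-(3,4,5-trimethoxyphenyl)prop-2-en-1-ol
Product: 4 (R)-1-(3,4,5-trimethoxyphenyl)prop-2-en-1-yl acetate
Conditions: immobilised Candida antarctica lipase B, vinyl acetate (3 equiv), MTBE, 30 °C, stopped near half conversion; chromatography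
Reagents that add atoms: vinyl acetate, C=COC(C)=O
Why: Lipase-catalysed kinetic resolution by transesterification should acylate the (R)-alcohol (Kazlauskas' rule), so the later C5 stereocentre is fixed in the acetate while the (S)-alcohol stays behind and is separated.

Step 3
Reactants: 4 (R)-1-(3,4,5-trimethoxyphenyl)prop-2-en-1-yl acetate
Product: 5 (R)-1-(3,4,5-trimethoxyphenyl)prop-2-en-1-ol
Conditions: K2CO3 (0.2 equiv), MeOH, 0 °C
Reagents that add atoms: none
Why: Base-catalysed transesterification (methanolysis) cleaves the acyl–oxygen bond, so the carbinol configuration is retained.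

Step 4
Reactants: 5 (R)-1-(3,4,5-trimethoxyphenyl)prop-2-en-1-ol; 6 acryloyl chloride
Product: 7 (R)-1-(3,4,5-trimethoxyphenyl)prop-2-en-1-yl acrylate
Conditions: Et3N, DMAP (cat.), CH2Cl2, 0 °C
Reagents that add atoms: none
Why: O-Acylation of a secondary alcohol by an acid chloride with an amine base should proceed without touching the stereocentre.

Step 5
Reactants: 7 (R)-1-(3,4,5-trimethoxyphenyl)prop-2-en-1-yl acrylate
Product: 8 (R)-5-(3,4,5-trimethoxyphenyl)furan-2(5H)-one
Conditions: second-generation Grubbs catalyst RuCl2(=CHPh)(H2IMes)(PCy3) (5 mol%), CH2Cl2 (0.01 M), 40 °C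
Reagents that add atoms: none
Why: Ring-closing metathesis between the acrylate and the allylic vinyl group should close the five-membered lactone with loss of ethylene, the carbene-ligated ruthenium catalyst tolerating the electron-poor acrylate and the neutral medium leaving the acidic C5–H untouched.

Step 6
Reactants: 9 (chloromethyl)isopropoxydimethylsilane
Product: 10 (isopropoxydimethylsilyl)methylmagnesium chloride (titrated THF solution)
Conditions: Mg turnings, BrCH2CH2Br (cat.), THF, reflux
Reagents that add atoms: magnesium, [Mg]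
Why: Grignard formation by insertion of magnesium into the C–Cl bond should be clean because the hindered isopropoxy group on silicon resists attack by the reagent's own carbanion.

Step 7
Reactants: 8 (R)-5-(3,4,5-trimethoxyphenyl)furan-2(5H)-one; 10 (isopropoxydimethylsilyl)methylmagnesium chloride; 11 formaldehyde
Product: 13 (3S,4R,5R)-3-(hydroxymethyl)-4-[(isopropoxydimethylsilyl)methyl]-5-(3,4,5-trimethoxyphenyl)oxolan-2-one, via chloromagnesium enolate 12 (not isolated)
Conditions: CuBr·SMe2 (0.2 equiv), THF/Me2S, −78 °C, 10 (1.3 equiv) added slowly to 8; then monomeric CH2O (THF solution from cracked paraformaldehyde, excess), −78 to −40 °C; cold pH 7 buffer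
Reagents that add atoms: none
Why: Transmetalation of the Grignard reagent to monovalent copper gives a soft silylmethylcopper species that adds to the β-carbon (C4) of the butenolide through a copper–alkene complex and reductive elimination, leaving chloromagnesium enolate 12, whose α-carbon (C3) then attacks monomeric formaldehyde in an aldol addition. The closest known reaction type is the three-component coupling of enones and butenolides (copper-mediated conjugate addition, then aldehyde capture of the enolate), combined with the copper-catalysed 1,4-addition of this silylmethyl Grignard reagent as a hydroxymethyl anion equivalent. The step closes no ring; it forms the C4–CH2Si and C3–CH2OH bonds and two stereocentres. C4 is controlled by the C5 aryl group, which covers one face of the nearly flat butenolide so that the silylmethyl group arrives trans to it. C3 is controlled by the new C4 substituent, which covers one face of the planar enolate so that formaldehyde enters trans to it. The step needs anti,anti diastereoselection, 1,4- over 1,2-addition and addition in preference to removal of the acidic C5–H; these should be secured by the substrate shielding just described, by slow addition at −78 °C so that the basic Grignard reagent is converted at once into the weakly basic organocopper species, and by omitting silyl chlorides so that the enolate remains a reactive magnesium enolate.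

Step 8
Reactants: 13 (3S,4R,5R)-3-(hydroxymethyl)-4-[(isopropoxydimethylsilyl)methyl]-5-(3,4,5-trimethoxyphenyl)oxolan-2-one
Product: 14 (3S,4S,5R)-3,4-bis(hydroxymethyl)-5-(3,4,5-trimethoxyphenyl)oxolan-2-one
Conditions: 30% aq H2O2, KF, KHCO3, THF/MeOH (1:1), 0 °C to rt, short reaction time
Reagents that add atoms: hydrogen peroxide, OO
Why: Tamao–Kumada oxidation should convert the C–Si bond into C–OH by hydroperoxide attack on the fluoride-activated alkoxysilane and carbon migration from silicon to oxygen, the weak bicarbonate base leaving the lactone and its three stereocentres unchanged.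

Step 9
Reactants: 14 (3S,4S,5R)-3,4-bis(hydroxymethyl)-5-(3,4,5-trimethoxyphenyl)oxolan-2-one
Product: 15 (3S,4S,5R)-3,4-bis[(tert-butyldimethylsilyloxy)methyl]-5-(3,4,5-trimethoxyphenyl)oxolan-2-one
Conditions: TBSCl (2.5 equiv), imidazole, DMF, 0 °C to rt
Reagents that add atoms: tert-butyldimethylsilyl chloride, CC(C)(C)[Si](C)(C)Cl
Why: Silylation of both primary alcohols under silyl chloride and imidazole conditions should be fast and removes the free hydroxyls that could otherwise attack the lactone carbonyl.

Step 10
Reactants: 16 4-bromo-2,6-dimethoxyphenol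
Product: 17 (4-bromo-2,6-dimethoxyphenoxy)(tert-butyl)dimethylsilane
Conditions: TBSCl, imidazole, DMF, rt
Reagents that add atoms: tert-butyldimethylsilyl chloride, CC(C)(C)[Si](C)(C)Cl
Why: O-Silylation of the phenol should proceed without affecting the para bromide and gives a ring A unit whose protecting group falls in the same final step as the alkyl silyl ethers.

Step 11
Reactants: 15 (3S,4S,5R)-3,4-bis[(tert-butyldimethylsilyloxy)methyl]-5-(3,4,5-trimethoxyphenyl)oxolan-2-one; 17 (4-bromo-2,6-dimethoxyphenoxy)(tert-butyl)dimethylsilane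
Product: 19 (3S,4S,5R)-2-[4-(tert-butyldimethylsilyloxy)-3,5-dimethoxyphenyl]-3,4-bis[(tert-butyldimethylsilyloxy)methyl]-5-(3,4,5-trimethoxyphenyl)oxolan-2-ol (anomer mixture, in equilibrium with its ring-opened hydroxy ketone form), via aryllithium 18 (not isolated)
Conditions: 17, n-BuLi (1.05 equiv), THF, −78 °C; then 15, −78 °C; pH 7 buffer quench at −78 °C
Reagents that add atoms: none
Why: Bromine–lithium exchange followed by 1,2-addition of the aryllithium to the γ-lactone carbonyl should stop after one addition because the tetrahedral lithium alkoxide persists at −78 °C, with C3, C4 and C5 untouched and the new hemiketal carbon formed as an inconsequential mixture.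

Step 12
Reactants: 19 (3S,4S,5R)-2-[4-(tert-butyldimethylsilyloxy)-3,5-dimethoxyphenyl]-3,4-bis[(tert-butyldimethylsilyloxy)methyl]-5-(3,4,5-trimethoxyphenyl)oxolan-2-ol
Product: 21 (2R,3S,4S,5R)-2-[4-(tert-butyldimethylsilyloxy)-3,5-dimethoxyphenyl]-3,4-bis[(tert-butyldimethylsilyloxy)methyl]-5-(3,4,5-trimethoxyphenyl)oxolane, via oxocarbenium ion 20 (not isolated)
Conditions: Et3SiH (5 equiv), BF3·OEt2 (2 equiv, promoter), CH2Cl2, −78 °C; aq NaHCO3
Reagents that add atoms: none
Why: Ionic hydrogenation, in which the Lewis acid ionises the hemiketal to the 2-aryl oxocarbenium ion 20 and the silane delivers hydride by inside attack on the envelope that holds the C3, C4 and C5 substituents pseudoequatorial (the face opposite the C4 arm), should place ring A trans to the C3 arm and so give the all-trans oxolane, which is also the most stable isomer.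

Step 13
Reactants: 21 (2R,3S,4S,5R)-2-[4-(tert-butyldimethylsilyloxy)-3,5-dimethoxyphenyl]-3,4-bis[(tert-butyldimethylsilyloxy)methyl]-5-(3,4,5-trimethoxyphenyl)oxolane
Product: 22 [(2R,3S,4S,5R)-2-(4-hydroxy-3,5-dimethoxyphenyl)-5-(3,4,5-trimethoxyphenyl)oxolane-3,4-diyl]dimethanol (CID56680032)
Conditions: Bu4NF (TBAF)/AcOH (1:1, 4 equiv), THF, 0 °C to rt
Reagents that add atoms: none
Why: Fluoride-mediated desilylation should cleave the two primary alkyl silyl ethers and the aryl silyl ether, the acetic acid buffer keeping the phenol protonated so that the benzylic C2–O bond is not opened through a quinone methide.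

## Compound list

1 | 3,4,5-trimethoxybenzaldehyde | COc1cc(C=O)cc(OC)c1OC | starting material
2 | vinylmagnesium bromide | C=C[Mg]Br | starting material
3 | rac-1-(3,4,5-trimethoxyphenyl)prop-2-en-1-ol | C=CC(O)c1cc(OC)c(OC)c(OC)c1 | intermediate
4 | (R)-1-(3,4,5-trimethoxyphenyl)prop-2-en-1-yl acetate | CC(=O)O[C@@H](c1cc(OC)c(OC)c(OC)c1)C=C | intermediate
5 | (R)-1-(3,4,5-trimethoxyphenyl)prop-2-en-1-ol | O[C@@H](c1cc(OC)c(OC)c(OC)c1)C=C | intermediate
6 | acryloyl chloride | C=CC(=O)Cl | starting material
7 | (R)-1-(3,4,5-trimethoxyphenyl)prop-2-en-1-yl acrylate | C=CC(=O)O[C@@H](c1cc(OC)c(OC)c(OC)c1)C=C | intermediate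
8 | (R)-5-(3,4,5-trimethoxyphenyl)furan-2(5H)-one | O=C1O[C@@H](c2cc(OC)c(OC)c(OC)c2)C=C1 | intermediate
9 | (chloromethyl)isopropoxydimethylsilane | CC(C)O[Si](C)(C)CCl | starting material
10 | (isopropoxydimethylsilyl)methylmagnesium chloride | CC(C)O[Si](C)(C)C[Mg]Cl | intermediate
11 | formaldehyde (monomeric, from paraformaldehyde) | C=O | starting material
12 | chloromagnesium enolate of (4R,5R)-4-[(isopropoxydimethylsilyl)methyl]-5-(3,4,5-trimethoxyphenyl)oxolan-2-one | Cl[Mg]OC1O[C@@H](c2cc(OC)c(OC)c(OC)c2)[C@H](C[Si](C)(C)OC(C)C)C=1 | intermediate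
13 | (3S,4R,5R)-3-(hydroxymethyl)-4-[(isopropoxydimethylsilyl)methyl]-5-(3,4,5-trimethoxyphenyl)oxolan-2-one (all-trans) | O=C1O[C@@H](c2cc(OC)c(OC)c(OC)c2)[C@H](C[Si](C)(C)OC(C)C)[C@H]1CO | intermediate
14 | (3S,4S,5R)-3,4-bis(hydroxymethyl)-5-(3,4,5-trimethoxyphenyl)oxolan-2-one | O=C1O[C@@H](c2cc(OC)c(OC)c(OC)c2)[C@H](CO)[C@H]1CO | intermediate
15 | (3S,4S,5R)-3,4-bis[(tert-butyldimethylsilyloxy)methyl]-5-(3,4,5-trimethoxyphenyl)oxolan-2-one | O=C1O[C@@H](c2cc(OC)c(OC)c(OC)c2)[C@H](CO[Si](C)(C)C(C)(C)C)[C@H]1CO[Si](C)(C)C(C)(C)C | intermediate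
16 | 4-bromo-2,6-dimethoxyphenol | COc1cc(Br)cc(OC)c1O | starting material
17 | (4-bromo-2,6-dimethoxyphenoxy)(tert-butyl)dimethylsilane | COc1cc(Br)cc(OC)c1O[Si](C)(C)C(C)(C)C | intermediate
18 | [4-(tert-butyldimethylsilyloxy)-3,5-dimethoxyphenyl]lithium | [Li]c1cc(OC)c(O[Si](C)(C)C(C)(C)C)c(OC)c1 | intermediate
19 | (3S,4S,5R)-2-[4-(tert-butyldimethylsilyloxy)-3,5-dimethoxyphenyl]-3,4-bis[(tert-butyldimethylsilyloxy)methyl]-5-(3,4,5-trimethoxyphenyl)oxolan-2-ol (anomer mixture) | COc1cc(C2(O)O[C@@H](c3cc(OC)c(OC)c(OC)c3)[C@H](CO[Si](C)(C)C(C)(C)C)[C@H]2CO[Si](C)(C)C(C)(C)C)cc(OC)c1O[Si](C)(C)C(C)(C)C | intermediate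
20 | 2-aryl oxocarbenium ion derived from 19 (C2=O1 cation; C3, C4, C5 as in 19) | COc1cc(C2=[O+][C@@H](c3cc(OC)c(OC)c(OC)c3)[C@H](CO[Si](C)(C)C(C)(C)C)[C@H]2CO[Si](C)(C)C(C)(C)C)cc(OC)c1O[Si](C)(C)C(C)(C)C | intermediate
21 | (2R,3S,4S,5R)-2-[4-(tert-butyldimethylsilyloxy)-3,5-dimethoxyphenyl]-3,4-bis[(tert-butyldimethylsilyloxy)methyl]-5-(3,4,5-trimethoxyphenyl)oxolane | COc1cc([C@@H]2O[C@@H](c3cc(OC)c(OC)c(OC)c3)[C@H](CO[Si](C)(C)C(C)(C)C)[C@H]2CO[Si](C)(C)C(C)(C)C)cc(OC)c1O[Si](C)(C)C(C)(C)C | intermediate
22 | [(2R,3S,4S,5R)-2-(4-hydroxy-3,5-dimethoxyphenyl)-5-(3,4,5-trimethoxyphenyl)oxolane-3,4-diyl]dimethanol | COc1cc([C@@H]2O[C@@H](c3cc(OC)c(OC)c(OC)c3)[C@H](CO)[C@H]2CO)cc(OC)c1O | target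

## Step count and risks

Total step count: 13. Longest linear sequence: 11 steps (steps 1 to 5, 7 to 9 and 11 to 13, from 3,4,5-trimethoxybenzaldehyde).

Steps most likely to fail:

**Step 7 (conjugate addition and formaldehyde capture).**
- What may go wrong: removal of the acidic C5 proton by the organometallic reagent (racemisation or consumption of the butenolide as a furanolate); slow transfer of the silylmethyl group from copper; incomplete capture of the enolate by formaldehyde; dehydration of the aldol to an α-methylene lactone on work-up.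
- Fallback: sets out from 8 and returns at 15, replacing the organometallic addition by a neutral radical one. Benzophenone-sensitised irradiation (350 nm) of 8 in methanol should add a hydroxymethyl radical to C4 trans to the aryl group, giving (4S,5R)-4-(hydroxymethyl)-5-(3,4,5-trimethoxyphenyl)oxolan-2-one F1. Silylation (TBSCl, imidazole) should give (4S,5R)-4-[(tert-butyldimethylsilyloxy)methyl]-5-(3,4,5-trimethoxyphenyl)oxolan-2-one F2. Enolisation with LiN(i-Pr)2 in THF at −78 °C and hydroxymethylation with monomeric formaldehyde, trans to the C4 arm, should give (3S,4S,5R)-4-[(tert-butyldimethylsilyloxy)methyl]-3-(hydroxymethyl)-5-(3,4,5-trimethoxyphenyl)oxolan-2-one F3. A second silylation leads to 15.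

**Step 8 (Tamao oxidation beside the lactone).**
- What may go wrong: migration of the lactone acyl group onto the newly freed C4 hydroxymethyl oxygen (translactonisation through a bicyclic tetrahedral intermediate); retro-aldol cleavage or dehydration of the β-hydroxy lactone in the basic peroxide medium.
- Fallback: sets out from 13 and returns at 22, keeping silicon in place until the lactone carbonyl has been consumed. Warming 13 with catalytic pyridinium p-toluenesulfonate in toluene, with removal of propan-2-ol, should close the six-membered cyclic silyl ether between the C3 and C4 arms, the trans-fused silyl ether lactone F4. Addition of aryllithium 18 at −78 °C should give the corresponding hemiketal F5. Et3SiH and BF3·OEt2 at −78 °C should give the 2,5-diaryl oxolane that still carries the cyclic silyl ether F6. Tamao oxidation of F6 (H2O2, KF, KHCO3, THF/MeOH), now without any carbonyl group in the molecule, should release both hydroxymethyl groups. The fluoride and methanol medium should also cleave the aryl silyl ether, leading to 22.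

**Step 12 (reduction of the hemiketal).**
- What may go wrong: poor facial selectivity in hydride delivery to the oxocarbenium ion (ring A ending cis to the C3 arm); epimerisation at C3 through the enol ether; loss of silyl ethers under the Lewis acid.
- Fallback: sets out from 15 and returns at 22, forming the C2–aryl bond on a C2–H centre instead of the C2–H bond on a C2–aryl centre. Reduction of 15 with i-Bu2AlH in CH2Cl2 at −78 °C should give the lactol (3S,4S,5R)-3,4-bis[(tert-butyldimethylsilyloxy)methyl]-5-(3,4,5-trimethoxyphenyl)oxolan-2-ol F7. Friedel–Crafts-type C-arylation with 2,6-dimethoxyphenol and BF3·OEt2 (attack para to the hydroxyl) should give 4-{(2R,3S,4S,5R)-3,4-bis[(tert-butyldimethylsilyloxy)methyl]-5-(3,4,5-trimethoxyphenyl)oxolan-2-yl}-2,6-dimethoxyphenol F8. Here the arene approaches anti to the C3 arm, and reversible benzylic ionisation should funnel material to the all-trans isomer. Desilylation with Bu4NF and AcOH leads to 22.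

## Further compounds

F1 | step 7 | (4S,5R)-4-(hydroxymethyl)-5-(3,4,5-trimethoxyphenyl)oxolan-2-one | O=C1O[C@@H](c2cc(OC)c(OC)c(OC)c2)[C@H](CO)C1
F2 | step 7 | (4S,5R)-4-[(tert-butyldimethylsilyloxy)methyl]-5-(3,4,5-trimethoxyphenyl)oxolan-2-one | O=C1O[C@@H](c2cc(OC)c(OC)c(OC)c2)[C@H](CO[Si](C)(C)C(C)(C)C)C1
F3 | step 7 | (3S,4S,5R)-4-[(tert-butyldimethylsilyloxy)methyl]-3-(hydroxymethyl)-5-(3,4,5-trimethoxyphenyl)oxolan-2-one | O=C1O[C@@H](c2cc(OC)c(OC)c(OC)c2)[C@H](CO[Si](C)(C)C(C)(C)C)[C@H]1CO
F4 | step 8 | trans-fused cyclic silyl ether lactone (C3–CH2–O–SiMe2–CH2–C4 six-membered ring on the 5-aryl oxolan-2-one) | O=C1O[C@@H](c3cc(OC)c(OC)c(OC)c3)[C@H](C[Si]2(C)C)[C@H]1CO2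
F5 | step 8 | hemiketal from F4 and the ring A aryllithium (anomer mixture) | COc1cc(C2(O)O[C@@H](c3cc(OC)c(OC)c(OC)c3)[C@H](C[Si]4(C)C)[C@H]2CO4)cc(OC)c1O[Si](C)(C)C(C)(C)C
F6 | step 8 | all-trans 2,5-diaryl oxolane carrying the cyclic silyl ether and the aryl silyl ether | COc1cc([C@@H]2O[C@@H](c3cc(OC)c(OC)c(OC)c3)[C@H](C[Si]4(C)C)[C@H]2CO4)cc(OC)c1O[Si](C)(C)C(C)(C)C
F7 | step 12 | (3S,4S,5R)-3,4-bis[(tert-butyldimethylsilyloxy)methyl]-5-(3,4,5-trimethoxyphenyl)oxolan-2-ol (anomer mixture) | OC1O[C@@H](c2cc(OC)c(OC)c(OC)c2)[C@H](CO[Si](C)(C)C(C)(C)C)[C@H]1CO[Si](C)(C)C(C)(C)C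
F8 | step 12 | 4-{(2R,3S,4S,5R)-3,4-bis[(tert-butyldimethylsilyloxy)methyl]-5-(3,4,5-trimethoxyphenyl)oxolan-2-yl}-2,6-dimethoxyphenol | COc1cc([C@@H]2O[C@@H](c3cc(OC)c(OC)c(OC)c3)[C@H](CO[Si](C)(C)C(C)(C)C)[C@H]2CO[Si](C)(C)C(C)(C)C)cc(OC)c1O
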